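**Plan**

1. Numbering: ring C1 (CHOH)–C2 (=CH)–C3 (C–CH2OH)–C4 (CHOH)–C5–C6 (epoxide, C6 quaternary); side chain C1′ (CHOH)–C2′=C3′(Me)–C4′=C5′; cyclohexyl C1″–C6″. The retrosynthesis first cuts C3′–C4′ (Suzuki–Miyaura) into a cyclohexyl vinylboronate (fragment B) and a core vinyl iodide (fragment A), then C2′=C3′ (iodo-Wittig).
2. In the core, a retro-Payne shift moves the epoxide from C5–C6 to C4–C5; removing that oxygen leaves a cyclohexa-1,3-diene C2=C3–C4=C5 whose sp3 carbons C1 and C6 carry trans oxygens. This ring is cut at C1–C2 and C5–C6 together.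
3. What allows this: C1′–C6–C1 is a masked dihydroxyacetone (a ketone carbon between two carbinol carbons). Its acetonide silyl enol ether is an electron-rich C1=C6 alkene whose C1–O/C6–O trans relation is locked by the dioxin ring. C2–C5 plus the CH2OH carbon map onto methyl 2-oxo-2H-pyran-5-carboxylate: its lactone bridge leaves as CO2, and its ester activates, directs, shields C2=C3 and ends as CH2OH.
4. Forward, fragment A: SAMP-hydrazone alkylation sets C1′; the pyranone cycloaddition builds the ring and sets C1 and C6 anti to the C1′ substituent; epoxidation anti to the C6 silyloxy group and Payne rearrangement set C4 and C5; then ester reduction, Z-iodo-olefination, deprotection, coupling, desilylation.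
5. Fragment B: Shi epoxidation of geranyl acetate sets C3″; a radical cyclisation mediated by trivalent titanium closes the cyclohexane with its exocyclic alkene and sets C1″ (cis to C3″–O); a Takai–Utimoto olefination gives the E-vinylboronate.

Key step: step 5

Remark: the sense of induction in steps 2 and 14 is taken from the accepted models for SAMP azaenolates and for the D-fructose-derived ketone; the enantiomeric auxiliary or ketone would be used if either proved opposite.

**Fragment A (core)**

Step 1
Reactants: 1 2,2-dimethyl-1,3-dioxan-5-one; 2 (S)-1-amino-2-(methoxymethyl)pyrrolidine (SAMP)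
Product: 3 (2S)-N-(2,2-dimethyl-1,3-dioxan-5-ylidene)-2-(methoxymethyl)pyrrolidin-1-amine
Conditions: benzene, reflux, water separator
Reagents that add atoms: none
Why: Hydrazone formation by condensation of a ketone with a 1,1-dialkylhydrazine should install the auxiliary cleanly without creating a stereocentre.

Step 2
Reactants: 3; 4 (chloromethoxy)triisopropylsilane
Product: 5 (2S)-N-[2,2-dimethyl-4-(triisopropylsilyloxymethyl)-1,3-dioxan-5-ylidene]-2-(methoxymethyl)pyrrolidin-1-amine (dioxane C4 arranged as in 6; C=N geometry not defined)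
Conditions: t-BuLi, THF, −78 °C; then 4, −100 → −20 °C
Reagents that add atoms: none
Why: In this SAMP-hydrazone α-alkylation the chelated lithium azaenolate should be attacked by the reactive α-chloro ether on the face remote from the methoxymethyl arm, which sets the future C1′ stereocentre as drawn.

Step 3
Reactants: 5
Product: 6 (4S)-2,2-dimethyl-4-(triisopropylsilyloxymethyl)-1,3-dioxan-5-one
Conditions: saturated aq. oxalic acid, Et2O, rt
Reagents that add atoms: water, O
Why: Two-phase oxalic acid hydrolysis of the hydrazone should release the ketone without epimerising the α-stereocentre or touching the acetonide and the silyl ether.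

Step 4
Reactants: 6
Product: 7 (4S)-2,2-dimethyl-4-(triisopropylsilyloxymethyl)-5-(trimethylsilyloxy)-4H-1,3-dioxine
Conditions: LiN(i-Pr)2, Me3SiCl (in situ quench), THF, −78 °C
Reagents that add atoms: chlorotrimethylsilane, C[Si](C)(C)Cl
Why: Kinetic deprotonation at the unsubstituted α-methylene and O-silylation (silyl enol ether formation) should give the ring-locked enol ether (enol CH = future C1, silyloxy carbon = future C6) with the two oxygens held trans and no new stereocentre.

Step 5
Reactants: 7; 8 methyl 2-oxo-2H-pyran-5-carboxylate (methyl coumalate)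
Product: 10 cis-fused diene ester methyl 2,2-dimethyl-4-(triisopropylsilyloxymethyl)-4a-(trimethylsilyloxy)-4a,8a-dihydro-4H-1,3-benzodioxine-7-carboxylate, via bridged lactone 9 (not isolated)
Conditions: toluene, N,O-bis(trimethylsilyl)acetamide (0.1 equiv), 100 °C, sealed tube
Reagents that add atoms: none
Why: The electron-poor 2-pyranone 8 and the doubly oxygenated enol ether 7 should combine in an inverse-electron-demand Diels–Alder reaction to the bridged lactone 9, which loses CO2 by retro-[4+2] at the same temperature to unveil the cyclohexa-1,3-diene 10; the closest known reaction type is the cycloaddition–decarboxylation cascade of coumalates with enol ethers. The carbocycle closes in one suprafacial [4+2] event that makes C1–C2 and C5–C6 together, the O–C(=O) bridge of the 2-oxabicyclo[2.2.2]octene being a temporary ring that is excised as CO2. Regiochemistry follows from matched polarity: the pyranone C6, β to the ester and δ to the lactone carbonyl, is the most electrophilic terminus and should bond to the enol-ether carbon β to the silyloxy group (C1), so the silyloxy carbon (C6) joins the pyranone C3. The trans relation of the C1 and C6 oxygens is fixed by the dioxin ring of 7 and the suprafacial addition, and both new stereocentres are set relative to C1′ by approach of 8 to the face of 7 opposite the pseudo-axial silyloxymethyl group (either bridge isomer of 9 gives the same diene). The step needs the diene to survive without losing trimethylsilanol, which would aromatise the ring; neutral, acid-scavenged conditions should secure this.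

Step 6
Reactants: 10
Product: 11 methyl 5,6-epoxy-2,2-dimethyl-4-(triisopropylsilyloxymethyl)-4a-(trimethylsilyloxy)-4a,5,6,8a-tetrahydro-4H-1,3-benzodioxine-7-carboxylate (epoxide trans to the 4a-silyloxy group)
Conditions: dimethyldioxirane, acetone, −40 → −20 °C
Reagents that add atoms: dimethyldioxirane, CC1(C)OO1
Why: Electrophilic epoxidation should take the C4=C5 alkene, since C2=C3 is deactivated by the ester, and should occur on the face opposite the pseudo-axial allylic silyloxy group at C6, which sets C4 and places the epoxide trans to the C6 oxygen.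

Step 7
Reactants: 11
Product: 13 methyl 4a,5-epoxy-6-hydroxy-2,2-dimethyl-4-(triisopropylsilyloxymethyl)-4a,5,6,8a-tetrahydro-4H-1,3-benzodioxine-7-carboxylate (6-OH trans to the epoxide), via tertiary alkoxide 12 (not isolated)
Conditions: Bu4NF (1.0 equiv), THF, −40 → 0 °C; aq. NH4Cl
Reagents that add atoms: none
Why: Fluoride should cleave the tertiary trimethylsilyl ether much faster than the primary triisopropylsilyl ether, and the alkoxide, held trans to the epoxide, should open it at C5 with inversion (Payne rearrangement) to the more substituted C5–C6 epoxide and the secondary C4 alkoxide, which fixes C5 and leaves the C4 hydroxyl trans to the epoxide.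

Step 8
Reactants: 13
Product: 14 the diol in which the ester of 13 is reduced to CH2OH (C4–OH and C3–CH2OH free)
Conditions: i-Bu2AlH (3.5 equiv), CH2Cl2, −78 °C; aq. KNaC4H4O6
Reagents that add atoms: none
Why: 1,2-Reduction of the conjugated ester with an aluminium hydride at low temperature should give the allylic alcohol and leave the epoxide, acetonide and silyl ether intact.

Step 9
Reactants: 14
Product: 15 bis-acetonide of 14 (second isopropylidene across C4–O and the C3–CH2–O), triisopropylsilyl ether retained
Conditions: 2,2-dimethoxypropane, pyridinium p-toluenesulfonate (cat.), CH2Cl2, rt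
Reagents that add atoms: 2,2-dimethoxypropane, COC(C)(C)OC
Why: Acid-catalysed transacetalisation should close the six-membered acetonide of the allylic 1,3-diol, masking both hydroxyls for the oxidation and olefination.

Step 10
Reactants: 15
Product: 16 primary alcohol (C1′–CH2OH) of the bis-acetonide
Conditions: Bu4NF, THF, 0 °C → rt; aq. NH4Cl
Reagents that add atoms: none
Why: Fluoride-mediated desilylation should free the primary alcohol while acetonides and epoxide, which now has no free neighbouring hydroxyl, stay unchanged.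

Step 11
Reactants: 16
Product: 17 aldehyde (C1′–CHO) of the bis-acetonide
Conditions: Dess–Martin periodinane, pyridine, CH2Cl2, 0 °C
Reagents that add atoms: none
Why: Dess–Martin oxidation under buffered, non-basic conditions should give the α-alkoxy aldehyde without epimerising C1′, and it would be used at once.

Step 12
Reactants: 17; 18 ethyltriphenylphosphonium iodide
Product: 19 (Z)-vinyl iodide: bis-acetonide bearing a (Z)-2-iodoprop-1-enyl group on C1′ (iodine cis to C1′)
Conditions: 18, n-BuLi, THF, 0 °C; I2, −78 °C; NaN(SiMe3)2, −78 °C; then 17, −78 → −20 °C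
Reagents that add atoms: iodine, II
Why: The Stork–Zhao-type Wittig reaction of the non-stabilised α-iodo ylide should pass through the kinetic cis-oxaphosphetane and give the (Z)-iodoalkene, which fixes the C2′=C3′ geometry with the methyl group trans to C1′.

Step 13
Reactants: 19
Product: 20 1-[(1S,2Z)-1-hydroxy-3-iodobut-2-en-1-yl]-4-(hydroxymethyl)-7-oxabicyclo[4.1.0]hept-3-ene-2,5-diol (ring stereocentres arranged as in 30)
Conditions: AcOH/H2O/THF (3:1:1), 40 °C
Reagents that add atoms: none
Why: Mild aqueous acid should hydrolyse both acetonides before the acid-labile dienyl carbinol exists, the epoxide being deactivated toward ionisation by its flanking oxygens.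

**Fragment B (cyclohexyl vinylboronate)**

Step 14
Reactants: 21 geranyl acetate
Product: 22 (2E)-5-[(2R)-3,3-dimethyloxiran-2-yl]-3-methylpent-2-en-1-yl acetate
Conditions: 1,2:4,5-di-O-isopropylidene-β-D-erythro-2,3-hexodiulo-2,6-pyranose (0.3 equiv), KHSO5, K2CO3, Bu4NHSO4 (cat.), MeCN/dimethoxymethane/aq. Na2B4O7, 0 °C
Reagents that add atoms: potassium peroxymonosulfate, [K+].[O-]S(=O)(=O)OO
Why: In the Shi epoxidation the chiral dioxirane should take the electron-rich 6,7-alkene in preference to the one deactivated by the allylic acetate, and its spiro transition state should deliver the (R)-epoxide, which sets the future C3″.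

Step 15
Reactants: 22
Product: 23 [(1S,3R)-3-hydroxy-2,2-dimethyl-6-methylidenecyclohexyl]methyl acetate
Conditions: Cp2TiCl2 (2.2 equiv), Mn, THF, rt; then 22; dilute aq. HCl
Reagents that add atoms: none
Why: Cp2TiCl (trivalent titanium) should open the epoxide to the tertiary radical, which cyclises 6-endo through a chair with the titanoxy and acetoxymethyl groups equatorial (C1″ cis to C3″–O); trapping by a second Cp2TiCl and β-hydride elimination should give the exocyclic alkene selectively.

Step 16
Reactants: 23
Product: 24 [(1S,3R)-3-(tert-butyldimethylsilyloxy)-2,2-dimethyl-6-methylidenecyclohexyl]methyl acetate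
Conditions: t-BuMe2SiOTf, 2,6-lutidine, CH2Cl2, 0 °C
Reagents that add atoms: tert-butyldimethylsilyl trifluoromethanesulfonate, CC(C)(C)[Si](C)(C)OS(=O)(=O)C(F)(F)F
Why: Silylation with the silyl triflate should protect the hindered secondary alcohol next to the gem-dimethyl group.

Step 17
Reactants: 24
Product: 25 [(1S,3R)-3-(tert-butyldimethylsilyloxy)-2,2-dimethyl-6-methylidenecyclohexyl]methanol
Conditions: K2CO3 (cat.), MeOH, rt
Reagents that add atoms: none
Why: Base-catalysed methanolysis should remove the acetate and leave the silyl ether.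

Step 18
Reactants: 25
Product: 26 (1S,3R)-3-(tert-butyldimethylsilyloxy)-2,2-dimethyl-6-methylidenecyclohexane-1-carbaldehyde
Conditions: Dess–Martin periodinane, pyridine, CH2Cl2, 0 °C
Reagents that add atoms: none
Why: Buffered Dess–Martin oxidation should give the β,γ-unsaturated aldehyde without epimerisation at C1″ or migration of the alkene into conjugation, and it would be used at once.

Step 19
Reactants: 26; 27 2-(dichloromethyl)-4,4,5,5-tetramethyl-1,3,2-dioxaborolane
Product: 28 2-{(E)-2-[(1S,3R)-3-(tert-butyldimethylsilyloxy)-2,2-dimethyl-6-methylidenecyclohexyl]ethenyl}-4,4,5,5-tetramethyl-1,3,2-dioxaborolane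
Conditions: CrCl2, LiI, 27, THF, rt
Reagents that add atoms: none
Why: In the Takai–Utimoto olefination the geminal dichromium species formed by divalent chromium from the dihalomethylboronate should add to the aldehyde and eliminate to the E-alkenylboronate under non-basic conditions that spare C1″.

**Union and end game**

Step 20
Reactants: 20; 28
Product: 29 3″-O-(tert-butyldimethylsilyl) ether of 30
Conditions: Pd(PPh3)4 (cat.), TlOEt, THF/H2O (3:1), rt
Reagents that add atoms: none
Why: Suzuki–Miyaura coupling at zerovalent palladium proceeds with retention at both alkenyl partners and should give the (2′Z,4′E)-diene, the thallium base allowing a fast room-temperature reaction that tolerates the free hydroxyls and the epoxide.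

Step 21
Reactants: 29
Product: 30 (1R,2S,5R,6S)-1-[(1S,2Z,4E)-1-hydroxy-5-[(1S,3R)-3-hydroxy-2,2-dimethyl-6-methylidenecyclohexyl]-3-methylpenta-2,4-dien-1-yl]-4-(hydroxymethyl)-7-oxabicyclo[4.1.0]hept-3-ene-2,5-diol
Conditions: Bu4NF, THF, rt; aq. NH4Cl
Reagents that add atoms: none
Why: Fluoride-mediated desilylation should remove the last protecting group without acid, which the allylic dienyl carbinol and the epoxide would not tolerate.

**Compound list**

1 | 2,2-dimethyl-1,3-dioxan-5-one | CC1(C)OCC(=O)CO1 | starting material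
2 | (S)-1-amino-2-(methoxymethyl)pyrrolidine (SAMP) | COC[C@@H]1CCCN1N | starting material
3 | (2S)-N-(2,2-dimethyl-1,3-dioxan-5-ylidene)-2-(methoxymethyl)pyrrolidin-1-amine | COC[C@@H]1CCCN1N=C2COC(C)(C)OC2 | intermediate
4 | (chloromethoxy)triisopropylsilane | CC(C)[Si](OCCl)(C(C)C)C(C)C | starting material
5 | SAMP hydrazone of 6 (dioxane C4 arranged as in 6; C=N geometry not defined) | CC(C)[Si](C(C)C)(C(C)C)OC[C@@H]1OC(C)(C)OCC1=NN2CCC[C@H]2COC | intermediate
6 | (4S)-2,2-dimethyl-4-(triisopropylsilyloxymethyl)-1,3-dioxan-5-one | CC(C)[Si](C(C)C)(C(C)C)OC[C@@H]1OC(C)(C)OCC1=O | intermediate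
7 | (4S)-2,2-dimethyl-4-(triisopropylsilyloxymethyl)-5-(trimethylsilyloxy)-4H-1,3-dioxine | CC(C)[Si](C(C)C)(C(C)C)OC[C@@H]1OC(C)(C)OC=C1O[Si](C)(C)C | intermediate
8 | methyl 2-oxo-2H-pyran-5-carboxylate (methyl coumalate) | COC(=O)C1=COC(=O)C=C1 | starting material
9 | bridged lactone cycloadduct (2-oxabicyclo[2.2.2]oct-5-en-3-one with the dioxane of 7 fused across the saturated two-carbon bridge; isomer with the silyloxy group pointing away from the lactone bridge drawn) | CC(C)[Si](C(C)C)(C(C)C)OC[C@@H]1OC(C)(C)O[C@@H]2[C@@]1(O[Si](C)(C)C)[C@H]3C=C(C(=O)OC)[C@@H]2OC3=O | intermediate (not isolated)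
10 | methyl 2,2-dimethyl-4-(triisopropylsilyloxymethyl)-4a-(trimethylsilyloxy)-4a,8a-dihydro-4H-1,3-benzodioxine-7-carboxylate (cis-fused; 4-CH2OSi, 4a-OSiMe3 and 8a-H on one face of the dioxane ring) | CC(C)[Si](C(C)C)(C(C)C)OC[C@@H]1OC(C)(C)O[C@H]2C=C(C(=O)OC)C=C[C@@]12O[Si](C)(C)C | intermediate
11 | 5,6-epoxide of 10, epoxide oxygen trans to the 4a-silyloxy group | CC(C)[Si](C(C)C)(C(C)C)OC[C@@H]1OC(C)(C)O[C@H]2C=C(C(=O)OC)[C@H]3O[C@H]3[C@@]12O[Si](C)(C)C | intermediate
12 | tertiary alkoxide from desilylation of 11 (tetrabutylammonium salt) | CC(C)[Si](C(C)C)(C(C)C)OC[C@@H]1OC(C)(C)O[C@H]2C=C(C(=O)OC)[C@H]3O[C@H]3[C@@]12[O-].CCCC[N+](CCCC)(CCCC)CCCC | intermediate (not isolated)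
13 | methyl 4a,5-epoxy-6-hydroxy-2,2-dimethyl-4-(triisopropylsilyloxymethyl)-4a,5,6,8a-tetrahydro-4H-1,3-benzodioxine-7-carboxylate (6-OH trans to the epoxide; epoxide oxygen trans to O1 at C8a) | CC(C)[Si](C(C)C)(C(C)C)OC[C@@H]1OC(C)(C)O[C@H]2C=C(C(=O)OC)[C@@H](O)[C@@H]3O[C@]123 | intermediate
14 | diol: 13 with CH2OH in place of the ester | CC(C)[Si](C(C)C)(C(C)C)OC[C@@H]1OC(C)(C)O[C@H]2C=C(CO)[C@@H](O)[C@@H]3O[C@]123 | intermediate
15 | bis-acetonide triisopropylsilyl ether | CC(C)[Si](C(C)C)(C(C)C)OC[C@@H]1OC(C)(C)O[C@H]2C=C4COC(C)(C)O[C@H]4[C@@H]3O[C@]123 | intermediate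
16 | bis-acetonide primary alcohol | OC[C@@H]1OC(C)(C)O[C@H]2C=C4COC(C)(C)O[C@H]4[C@@H]3O[C@]123 | intermediate
17 | bis-acetonide aldehyde | O=C[C@@H]1OC(C)(C)O[C@H]2C=C4COC(C)(C)O[C@H]4[C@@H]3O[C@]123 | intermediate
18 | ethyltriphenylphosphonium iodide | CC[P+](c1ccccc1)(c1ccccc1)c1ccccc1.[I-] | starting material
19 | bis-acetonide (Z)-2-iodoprop-1-enyl compound | C/C(I)=C/[C@@H]1OC(C)(C)O[C@H]2C=C4COC(C)(C)O[C@H]4[C@@H]3O[C@]123 | intermediate
20 | 1-[(1S,2Z)-1-hydroxy-3-iodobut-2-en-1-yl]-4-(hydroxymethyl)-7-oxabicyclo[4.1.0]hept-3-ene-2,5-diol (ring as in 30) | C/C(I)=C/[C@H](O)[C@]12O[C@H]1[C@H](O)C(CO)=C[C@@H]2O | intermediate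
21 | geranyl acetate | CC(C)=CCC/C(C)=C/COC(C)=O | starting material
22 | (2E)-5-[(2R)-3,3-dimethyloxiran-2-yl]-3-methylpent-2-en-1-yl acetate | CC1(C)O[C@@H]1CC/C(C)=C/COC(C)=O | intermediate
23 | [(1S,3R)-3-hydroxy-2,2-dimethyl-6-methylidenecyclohexyl]methyl acetate | C=C1CC[C@@H](O)C(C)(C)[C@H]1COC(C)=O | intermediate
24 | [(1S,3R)-3-(tert-butyldimethylsilyloxy)-2,2-dimethyl-6-methylidenecyclohexyl]methyl acetate | C=C1CC[C@@H](O[Si](C)(C)C(C)(C)C)C(C)(C)[C@H]1COC(C)=O | intermediate
25 | [(1S,3R)-3-(tert-butyldimethylsilyloxy)-2,2-dimethyl-6-methylidenecyclohexyl]methanol | C=C1CC[C@@H](O[Si](C)(C)C(C)(C)C)C(C)(C)[C@H]1CO | intermediate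
26 | (1S,3R)-3-(tert-butyldimethylsilyloxy)-2,2-dimethyl-6-methylidenecyclohexane-1-carbaldehyde | C=C1CC[C@@H](O[Si](C)(C)C(C)(C)C)C(C)(C)[C@H]1C=O | intermediate
27 | 2-(dichloromethyl)-4,4,5,5-tetramethyl-1,3,2-dioxaborolane | ClC(Cl)B1OC(C)(C)C(C)(C)O1 | starting material
28 | 2-{(E)-2-[(1S,3R)-3-(tert-butyldimethylsilyloxy)-2,2-dimethyl-6-methylidenecyclohexyl]ethenyl}-4,4,5,5-tetramethyl-1,3,2-dioxaborolane | C=C1CC[C@@H](O[Si](C)(C)C(C)(C)C)C(C)(C)[C@H]1/C=C/B2OC(C)(C)C(C)(C)O2 | intermediate
29 | 3″-O-(tert-butyldimethylsilyl) ether of 30 | C=C1CC[C@@H](O[Si](C)(C)C(C)(C)C)C(C)(C)[C@H]1/C=C/C(C)=C\[C@H](O)[C@]12O[C@H]1[C@H](O)C(CO)=C[C@@H]2O | intermediate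
30 | (1R,2S,5R,6S)-1-[(1S,2Z,4E)-1-hydroxy-5-[(1S,3R)-3-hydroxy-2,2-dimethyl-6-methylidenecyclohexyl]-3-methylpenta-2,4-dien-1-yl]-4-(hydroxymethyl)-7-oxabicyclo[4.1.0]hept-3-ene-2,5-diol | C=C1CC[C@@H](O)C(C)(C)[C@H]1/C=C/C(C)=C\[C@H](O)[C@]12O[C@H]1[C@H](O)C(CO)=C[C@@H]2O | target

**Step count and risks**

Total: 21 steps. Longest linear sequence: 15 steps (steps 1–13, 20, 21).

Steps most likely to fail:

1. Step 5. The cycloaddition may be slow at the fully substituted enol carbon, the pyranone may approach the wrong face, or the diene may lose trimethylsilanol and aromatise. The fallback sets out from 6 and returns at 14; it makes the two ring bonds one after the other by ionic chemistry. The kinetic lithium enolate of 6 (LiN(i-Pr)2, THF, −78 °C) would be added in conjugate fashion to but-3-yn-2-one, and the resulting enedione closed by intramolecular aldol addition under pyrrolidinium acetate to the cis-fused ketol F1. α′-Iodination of F1 (LiN(SiMe3)2, then I2), with displacement of the epimerisable iodide by the tertiary alkoxide, would give the epoxy enone F2. Morita–Baylis–Hillman hydroxymethylation (aqueous formaldehyde, imidazole) would give the hydroxymethyl enone F3, and Luche reduction (NaBH4, CeCl3) from the epoxide face would give 14, after which the route continues at step 9.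

2. Step 6. The oxidant may attack the face that carries the silyloxy group, giving a cis-epoxy silyl ether that cannot undergo the Payne shift of step 7. The fallback sets out from 10 and returns at 11; it turns the facial preference round by way of a halohydrin. N-Bromosuccinimide in wet dimethyl sulfoxide (NaHCO3) would place bromine on the face that electrophiles prefer and water trans to it, giving the bromohydrin F4 (the regioisomer would serve equally). K2CO3 in acetonitrile would then close the epoxide on the opposite face, which is 11.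

3. Step 12. The basic ylide may enolise the α-alkoxy aldehyde, with β-elimination that opens the epoxide, or Z selectivity may erode. The fallback sets out from 17 and returns at 29. Corey–Fuchs dibromo-olefination (CBr4, PPh3, Et3N) would give the 1,1-dibromoalkene F5. A trans-selective Negishi monomethylation (MeZnCl, PdCl2(DPEphos)) at the bromide trans to the ring substituent would give the (Z)-bromoalkene F6. Acetonide hydrolysis as in step 13 would give the tetraol bromide F7, and Suzuki–Miyaura coupling of F7 with 28 under the conditions of step 20 would give 29.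

**Further compounds**

F1 | step 5 | cis-fused ketol 4a-hydroxy-2,2-dimethyl-4-(triisopropylsilyloxymethyl)-4a,5-dihydro-4H-1,3-benzodioxin-6(8aH)-one | CC(C)[Si](C(C)C)(C(C)C)OC[C@@H]1OC(C)(C)O[C@H]2C=CC(=O)C[C@@]12O
F2 | step 5 | epoxy enone 4a,5-epoxy-2,2-dimethyl-4-(triisopropylsilyloxymethyl)-4a,5-dihydro-4H-1,3-benzodioxin-6(8aH)-one | CC(C)[Si](C(C)C)(C(C)C)OC[C@@H]1OC(C)(C)O[C@H]2C=CC(=O)[C@@H]3O[C@]123
F3 | step 5 | 7-(hydroxymethyl) derivative of F2 | CC(C)[Si](C(C)C)(C(C)C)OC[C@@H]1OC(C)(C)O[C@H]2C=C(CO)C(=O)[C@@H]3O[C@]123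
F4 | step 6 | bromohydrin of 10 (5-bromo cis to the 4a-silyloxy group, 6-hydroxy trans to bromine) | CC(C)[Si](C(C)C)(C(C)C)OC[C@@H]1OC(C)(C)O[C@H]2C=C(C(=O)OC)[C@@H](O)[C@H](Br)[C@@]12O[Si](C)(C)C
F5 | step 12 | bis-acetonide 2,2-dibromoethenyl compound | BrC(Br)=C[C@@H]1OC(C)(C)O[C@H]2C=C4COC(C)(C)O[C@H]4[C@@H]3O[C@]123
F6 | step 12 | bis-acetonide (Z)-2-bromoprop-1-enyl compound | C/C(Br)=C/[C@@H]1OC(C)(C)O[C@H]2C=C4COC(C)(C)O[C@H]4[C@@H]3O[C@]123
F7 | step 12 | 1-[(1S,2Z)-3-bromo-1-hydroxybut-2-en-1-yl]-4-(hydroxymethyl)-7-oxabicyclo[4.1.0]hept-3-ene-2,5-diol (ring as in 30) | C/C(Br)=C/[C@H](O)[C@]12O[C@H]1[C@H](O)C(CO)=C[C@@H]2O
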